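**Retrosynthetic overview**
- The target comes from a 3-oxo-4,5-epoxygermacra-1(10),11-diene (6-O-silyl) by C3 ketone reduction, C3 tigloylation and C6 acetylation.
- Key disconnection (C4–C5 and O–C4): a SmI2-driven reductive Darzens ring closure of an acyclic α,α-dichloroketone aldehyde closes the ten-membered carbocycle and the oxirane in one flask.
- The C6/C7 stereodiad of that precursor comes from a catalytic asymmetric glyoxylate–ene reaction on the terminal prenyl alkene of a geranyl 1,1-dichloroethyl ketone.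
- That ketone comes from methyl homogeranate and 1,1-dichloroethyllithium; the ester comes from geranyl chloride, CO and MeOH.
- Ring order: no ring before step 7; there the carbocycle forms first (C4–C5 bond), then the oxirane (O–C4 bond).

Assumption: only carbon building blocks are numbered (CO, MeOH, TESCl and Ac2O appear as atom-adding reagents); locants C1–C15 in the "Why" lines are germacrane locants (oxirane C4–C5, tiglate on C3, acetate on C6, isopropenyl on C7, ring alkene C1=C10).

**Step 1**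
Reactants: 1 geranyl chloride, (2E)-1-chloro-3,7-dimethylocta-2,6-diene
Product: 2 methyl (3E)-4,8-dimethylnona-3,7-dienoate (methyl homogeranate)
Conditions: CO (20 bar), MeOH, Pd(OAc)2 (2 mol %), PPh3 (4 mol %), i-Pr2NEt, THF, 50 °C
Reagents that add atoms: carbon monoxide [C-]#[O+]; methanol CO
Why: Pd-catalysed allylic alkoxycarbonylation (Tsuji type), in which Pd(0) ionises the allylic chloride to the syn-π-allyl complex, CO inserts at the unhindered primary terminus and methanol cleaves the acyl–Pd bond, so the linear β,γ-unsaturated ester forms with the E geometry retained and no stereocentre is made.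

**Step 2**
Reactants: 2 methyl (3E)-4,8-dimethylnona-3,7-dienoate; 3 1,1-dichloroethane
Product: 4 (5E)-2,2-dichloro-6,10-dimethylundeca-5,9-dien-3-one
Conditions: 3, n-BuLi, THF/Et2O/pentane (4:1:1), −100 °C; then 2, −100 °C; AcOH/THF quench at −100 °C
Reagents that add atoms: none
Why: Acylation of a Köbrich carbenoid (1,1-dichloroethyllithium) by the ester, whose tetrahedral lithium hemiketal is stable at −100 °C and collapses only on the cold acidic quench, so the α,α-dichloroketone is not over-added and the β,γ-alkene is not isomerised; no stereocentre is made.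

**Step 3**
Reactants: 4 (5E)-2,2-dichloro-6,10-dimethylundeca-5,9-dien-3-one; 5 ethyl glyoxylate
Product: 6 ethyl (2R,3S,6E)-10,10-dichloro-2-hydroxy-6-methyl-9-oxo-3-(prop-1-en-2-yl)undec-6-enoate
Conditions: (R)-BINOL (10 mol %), TiCl2(Oi-Pr)2 (10 mol %), 4 Å MS, CH2Cl2, −30 °C
Reagents that add atoms: none
Why: Ti–BINOL-catalysed glyoxylate–ene reaction at the terminal trisubstituted alkene only (the inner alkene is deactivated by the allylic dichloroacyl group), with C–C bond formation at its CH carbon and hydrogen transfer from a methyl group to give the isopropenyl unit; the (R)-BINOL–Ti glyoxylate chelate sets C6 as R and the syn-selective six-membered ene transition state expected for trisubstituted enes sets C7 as S.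

**Step 4**
Reactants: 6 ethyl (2R,3S,6E)-10,10-dichloro-2-hydroxy-6-methyl-9-oxo-3-(prop-1-en-2-yl)undec-6-enoate
Product: 7 ethyl (2R,3S,6E)-10,10-dichloro-6-methyl-9-oxo-3-(prop-1-en-2-yl)-2-[(triethylsilyl)oxy]undec-6-enoate
Conditions: TESCl, imidazole, DMAP (cat.), CH2Cl2, 0 °C
Reagents that add atoms: chlorotriethylsilane CC[Si](Cl)(CC)CC
Why: Standard silylation of a secondary α-hydroxy ester under weakly basic conditions that leave the dichloroketone untouched; the bulky, non-chelating silyl ether is chosen to steer step 7 and no stereocentre is touched.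

**Step 5**
Reactants: 7 ethyl (2R,3S,6E)-10,10-dichloro-6-methyl-9-oxo-3-(prop-1-en-2-yl)-2-[(triethylsilyl)oxy]undec-6-enoate
Product: 8 (2R,3S,6E)-10,10-dichloro-6-methyl-3-(prop-1-en-2-yl)-2-[(triethylsilyl)oxy]undec-6-ene-1,9-diol (both C9 epimers)
Conditions: DIBAL-H (5 equiv), CH2Cl2, −78 → 0 °C; Rochelle salt work-up
Reagents that add atoms: none
Why: Exhaustive hydride reduction of ester and ketone by DIBAL-H, which spares C–Cl bonds, alkenes and the silyl ether; the new carbinol centre is formed unselectively on purpose because step 6 removes it.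

**Step 6**
Reactants: 8 (2R,3S,6E)-10,10-dichloro-6-methyl-3-(prop-1-en-2-yl)-2-[(triethylsilyl)oxy]undec-6-ene-1,9-diol
Product: 9 (2R,3S,6E)-10,10-dichloro-6-methyl-9-oxo-3-(prop-1-en-2-yl)-2-[(triethylsilyl)oxy]undec-6-enal
Conditions: Dess–Martin periodinane (3 equiv), NaHCO3, CH2Cl2, 0 °C → rt
Reagents that add atoms: none
Why: Buffered Dess–Martin double oxidation takes the primary alcohol to the aldehyde and the secondary alcohol to the ketone under neutral conditions, so the α-silyloxy aldehyde centre (C6) is not epimerised and the β,γ-alkene does not move into conjugation.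

**Step 7**
Reactants: 9 (2R,3S,6E)-10,10-dichloro-6-methyl-9-oxo-3-(prop-1-en-2-yl)-2-[(triethylsilyl)oxy]undec-6-enal
Product: 11 (1S,4E,8S,9R,10R)-1,5-dimethyl-8-(prop-1-en-2-yl)-9-[(triethylsilyl)oxy]-11-oxabicyclo[8.1.0]undec-4-en-2-one, via macrocyclic chlorohydrin 10 (not isolated)
Conditions: SmI2 (2.1 equiv, 0.1 M in THF) added over 3 h to 9 (0.002 M), THF, −78 °C; then MeOH, DBU, −78 → 0 °C
Reagents that add atoms: none
Why: Proposed new method: two SmI2 reduce one C–Cl bond of the gem-dichloroketone (far easier to reduce than the aldehyde or the monochloride) to a regiodefined Sm(III) α-chloroenolate that cannot enolise towards the allylic CH2, the Sm(III) centre binds the aldehyde and closes the ten-membered ring by a templated aldol (C4–C5 bond) with Felkin–Anh attack anti to the C6 silyloxy group (sets C5), the closed transition state places C3 and C6 on opposite sides (sets C4), and after protonation DBU drives anti-periplanar displacement of the remaining chloride by the C5 oxygen (inversion at C4) to the trans oxirane; the closest known reactions are the SmI2-mediated intramolecular Reformatsky closure of medium rings, the SmI2 aldol of α,α-dichloroketones with aldehydes to α-chloro-β-hydroxy ketones, and the Darzens closure of such chlorohydrins.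

**Step 8**
Reactants: 11 (1S,4E,8S,9R,10R)-1,5-dimethyl-8-(prop-1-en-2-yl)-9-[(triethylsilyl)oxy]-11-oxabicyclo[8.1.0]undec-4-en-2-one
Product: 12 (1R,2S,4E,8S,9R,10R)-1,5-dimethyl-8-(prop-1-en-2-yl)-9-[(triethylsilyl)oxy]-11-oxabicyclo[8.1.0]undec-4-en-2-ol
Conditions: (R)-Me-CBS (0.5 equiv), catecholborane (2 equiv), toluene, −78 °C; MeOH quench
Reagents that add atoms: none
Why: Corey–Bakshi–Shibata reduction under reagent control, with the fully substituted oxirane carbon as the large group and the ring CH2 as the small group, so the (R)-oxazaborolidine delivers hydride to give the (S)-carbinol at C3; catecholborane at −78 °C does not hydroborate the alkenes or open the oxirane.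

**Step 9**
Reactants: 12 (1R,2S,4E,8S,9R,10R)-1,5-dimethyl-8-(prop-1-en-2-yl)-9-[(triethylsilyl)oxy]-11-oxabicyclo[8.1.0]undec-4-en-2-ol; 13 tigloyl chloride, (2E)-2-methylbut-2-enoyl chloride
Product: 14 (1R,2S,4E,8S,9R,10R)-1,5-dimethyl-8-(prop-1-en-2-yl)-9-[(triethylsilyl)oxy]-11-oxabicyclo[8.1.0]undec-4-en-2-yl (2E)-2-methylbut-2-enoate
Conditions: 13, pyridine, DMAP, CH2Cl2, 0 °C → rt
Reagents that add atoms: none
Why: DMAP-catalysed acylation of the hindered secondary alcohol with retention at C3, using pyridine (too weak a base to form the vinylketene) so the tiglate stays E and conjugated.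

**Step 10**
Reactants: 14 (1R,2S,4E,8S,9R,10R)-1,5-dimethyl-8-(prop-1-en-2-yl)-9-[(triethylsilyl)oxy]-11-oxabicyclo[8.1.0]undec-4-en-2-yl (2E)-2-methylbut-2-enoate
Product: 16 (1R,2S,4E,8S,9R,10R)-9-acetoxy-1,5-dimethyl-8-(prop-1-en-2-yl)-11-oxabicyclo[8.1.0]undec-4-en-2-yl (2E)-2-methylbut-2-enoate (target CNP0400048.1), via free C9 alcohol 15 (not isolated)
Conditions: TBAF/AcOH (1:1), THF, 0 °C → rt; then Et3N, Ac2O, DMAP, rt
Reagents that add atoms: acetic anhydride CC(=O)OC(C)=O
Why: Buffered fluoride desilylation gives the neutral C6 alcohol (no alkoxide, so no Payne rearrangement and no acid-induced transannular opening of the oxirane), which is acetylated in the same flask by DMAP-catalysed acylation with retention at C6.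

**Compound list**
1 | geranyl chloride, (2E)-1-chloro-3,7-dimethylocta-2,6-diene | CC(C)=CCC/C(C)=C/CCl | starting material
2 | methyl (3E)-4,8-dimethylnona-3,7-dienoate | CC(C)=CCC/C(C)=C/CC(=O)OC | intermediate
3 | 1,1-dichloroethane | CC(Cl)Cl | starting material
4 | (5E)-2,2-dichloro-6,10-dimethylundeca-5,9-dien-3-one | CC(C)=CCC/C(C)=C/CC(=O)C(C)(Cl)Cl | intermediate
5 | ethyl glyoxylate | CCOC(=O)C=O | starting material
6 | ethyl (2R,3S,6E)-10,10-dichloro-2-hydroxy-6-methyl-9-oxo-3-(prop-1-en-2-yl)undec-6-enoate | CCOC(=O)[C@H](O)[C@@H](CC/C(C)=C/CC(=O)C(C)(Cl)Cl)C(C)=C | intermediate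
7 | ethyl (2R,3S,6E)-10,10-dichloro-6-methyl-9-oxo-3-(prop-1-en-2-yl)-2-[(triethylsilyl)oxy]undec-6-enoate | CCOC(=O)[C@H](O[Si](CC)(CC)CC)[C@@H](CC/C(C)=C/CC(=O)C(C)(Cl)Cl)C(C)=C | intermediate
8 | (2R,3S,6E)-10,10-dichloro-6-methyl-3-(prop-1-en-2-yl)-2-[(triethylsilyl)oxy]undec-6-ene-1,9-diol (C9 epimers) | OC[C@H](O[Si](CC)(CC)CC)[C@@H](CC/C(C)=C/CC(O)C(C)(Cl)Cl)C(C)=C | intermediate
9 | (2R,3S,6E)-10,10-dichloro-6-methyl-9-oxo-3-(prop-1-en-2-yl)-2-[(triethylsilyl)oxy]undec-6-enal | O=C[C@H](O[Si](CC)(CC)CC)[C@@H](CC/C(C)=C/CC(=O)C(C)(Cl)Cl)C(C)=C | intermediate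
10 | (3E,7S,8R,9R,10R)-10-chloro-9-hydroxy-4,10-dimethyl-7-(prop-1-en-2-yl)-8-[(triethylsilyl)oxy]cyclodec-3-en-1-one | C=C(C)[C@@H]1CC/C(C)=C/CC(=O)[C@](C)(Cl)[C@H](O)[C@@H]1O[Si](CC)(CC)CC | intermediate
11 | (1S,4E,8S,9R,10R)-1,5-dimethyl-8-(prop-1-en-2-yl)-9-[(triethylsilyl)oxy]-11-oxabicyclo[8.1.0]undec-4-en-2-one | C=C(C)[C@@H]1CC/C(C)=C/CC(=O)[C@@]2(C)O[C@@H]2[C@@H]1O[Si](CC)(CC)CC | intermediate
12 | (1R,2S,4E,8S,9R,10R)-1,5-dimethyl-8-(prop-1-en-2-yl)-9-[(triethylsilyl)oxy]-11-oxabicyclo[8.1.0]undec-4-en-2-ol | C=C(C)[C@@H]1CC/C(C)=C/C[C@H](O)[C@@]2(C)O[C@@H]2[C@@H]1O[Si](CC)(CC)CC | intermediate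
13 | tigloyl chloride, (2E)-2-methylbut-2-enoyl chloride | C/C=C(\C)C(=O)Cl | starting material
14 | (1R,2S,4E,8S,9R,10R)-1,5-dimethyl-8-(prop-1-en-2-yl)-9-[(triethylsilyl)oxy]-11-oxabicyclo[8.1.0]undec-4-en-2-yl (2E)-2-methylbut-2-enoate | C=C(C)[C@@H]1CC/C(C)=C/C[C@H](OC(=O)/C(C)=C/C)[C@@]2(C)O[C@@H]2[C@@H]1O[Si](CC)(CC)CC | intermediate
15 | (1R,2S,4E,8S,9R,10R)-9-hydroxy-1,5-dimethyl-8-(prop-1-en-2-yl)-11-oxabicyclo[8.1.0]undec-4-en-2-yl (2E)-2-methylbut-2-enoate | C=C(C)[C@@H]1CC/C(C)=C/C[C@H](OC(=O)/C(C)=C/C)[C@@]2(C)O[C@@H]2[C@@H]1O | intermediate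
16 | (1R,2S,4E,8S,9R,10R)-9-acetoxy-1,5-dimethyl-8-(prop-1-en-2-yl)-11-oxabicyclo[8.1.0]undec-4-en-2-yl (2E)-2-methylbut-2-enoate | C=C(C)[C@@H]1CC/C(C)=C/C[C@H](OC(=O)/C(C)=C/C)[C@@]2(C)O[C@@H]2[C@@H]1OC(C)=O | target

**Step count and risks**
Total step count: 10 (steps 7 and 10 are each two-stage, one-flask operations). Longest linear sequence: 10 steps from 1.

The three steps most likely to fail:

Step 7 is the most exposed. The ten-membered ring may not close cleanly, SmI2 may over-reduce the chlorohydrin, or the aldol may give the chlorohydrin that leads to the cis oxirane. The fallback sets out from 9 and no longer closes the oxirane in the ring-forming flask. Excess CrCl2 with catalytic LiI in THF (chromium Reformatsky addition, then reductive β-elimination of the Cr(III) chlorohydrinate on the Cr(III) template) should give the macrocyclic dienone (2E,4S,5S,8E)-2,8-dimethyl-5-(prop-1-en-2-yl)-4-[(triethylsilyl)oxy]cyclodeca-2,8-dien-1-one F1. Weitz–Scheffer epoxidation of its electron-poor C4=C5 bond (t-BuOOH, DBU, CH2Cl2), stepwise and anti to the C6 silyloxy group, gives the trans oxirane and comes back to the route at 11.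

Step 3 may deliver the wrong relative configuration at C6/C7 if the catalyst turns out anti-selective on this ene. The fallback sets out from 4 and uses the (S)-BINOL–Ti catalyst, which in that case gives ethyl (2S,3S,6E)-10,10-dichloro-2-hydroxy-6-methyl-9-oxo-3-(prop-1-en-2-yl)undec-6-enoate F2, with C7 correct and C6 wrong. Mitsunobu inversion at C6 with chloroacetic acid (PPh3, DIAD) gives ethyl (2R,3S,6E)-10,10-dichloro-2-[(chloroacetyl)oxy]-6-methyl-9-oxo-3-(prop-1-en-2-yl)undec-6-enoate F3. Neutral cleavage of the chloroacetate with thiourea and NaHCO3 in EtOH (no alkoxide, so no Favorskii reaction of the dichloroketone) comes back to the route at 6.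

Step 8 may give the wrong C3 epimer if the conformation of the medium ring overrides the catalyst. The fallback sets out from 11 and uses substrate control: Luche reduction (NaBH4, CeCl3, MeOH, −78 °C) to whichever alcohol the ring prefers. If that is (1R,2R,4E,8S,9R,10R)-1,5-dimethyl-8-(prop-1-en-2-yl)-9-[(triethylsilyl)oxy]-11-oxabicyclo[8.1.0]undec-4-en-2-ol F4, Mitsunobu esterification with tiglic acid (PPh3, DIAD) inverts C3 and installs the tiglate in the same operation. This comes back to the route at 14 and bypasses 12 and step 9.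

**Further compounds**
F1 | step 7 | (2E,4S,5S,8E)-2,8-dimethyl-5-(prop-1-en-2-yl)-4-[(triethylsilyl)oxy]cyclodeca-2,8-dien-1-one | C=C(C)[C@@H]1CC/C(C)=C/CC(=O)/C(C)=C/[C@@H]1O[Si](CC)(CC)CC
F2 | step 3 | ethyl (2S,3S,6E)-10,10-dichloro-2-hydroxy-6-methyl-9-oxo-3-(prop-1-en-2-yl)undec-6-enoate | CCOC(=O)[C@@H](O)[C@@H](CC/C(C)=C/CC(=O)C(C)(Cl)Cl)C(C)=C
F3 | step 3 | ethyl (2R,3S,6E)-10,10-dichloro-2-[(chloroacetyl)oxy]-6-methyl-9-oxo-3-(prop-1-en-2-yl)undec-6-enoate | CCOC(=O)[C@H](OC(=O)CCl)[C@@H](CC/C(C)=C/CC(=O)C(C)(Cl)Cl)C(C)=C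
F4 | step 8 | (1R,2R,4E,8S,9R,10R)-1,5-dimethyl-8-(prop-1-en-2-yl)-9-[(triethylsilyl)oxy]-11-oxabicyclo[8.1.0]undec-4-en-2-ol | C=C(C)[C@@H]1CC/C(C)=C/C[C@@H](O)[C@@]2(C)O[C@@H]2[C@@H]1O[Si](CC)(CC)CC
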